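The numbers in the tables stem from a simulated flask with constants of no real substance; noise was put on by code.

In a one-step world, with the incoming ligand held at its charge, the starting complex would decay pseudo-first-order, and ln(1/f), with f the fraction of the charge left, would climb straight with time. The quick number requested concerns this row:

in all of them: starting complex 0.056 M

| flask | incoming ligand | remark | time |
|---|---|---|---|
| ochre | 1.5 equiv | run made earlier |  |
| amber | 10 equiv | run made earlier |  |
| spring | 1.00 equiv |  | 4.0 h |
| winter | 2.00 equiv |  | 4.0 h |
| autumn | 4.00 equiv |  | 4.0 h |
| midnight | 8.00 equiv |  | 4.0 h |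

| run | time / h | complex with one exchanged / % | starting complex / % |
|---|---|---|---|
| ochre | 0.250 | 5 | 95 |
| ochre | 0.333 | 8 | 93 |
| ochre | 0.500 | 5 | 93 |
| ochre | 0.833 | 10 | 94 |
| ochre | 1.33 | 15 | 87 |
| ochre | 2.00 | 19 | 85 |
| ochre | 3.00 | 14 | 80 |
| amber | 0.250 | 19 | 74 |
| amber | 0.333 | 23 | 68 |
| amber | 0.500 | 24 | 61 |
| amber | 0.833 | 24 | 45 |
| amber | 1.33 | 23 | 35 |
| amber | 2.00 | 20 | 24 |
| amber | 3.00 | 16 | 20 |

(standard deviation of a reading: 2 percentage points)

- the numbers in the tables scatter with a standard deviation of 2 percentage points
- on the list of suspects stand: complex with one exchanged + incoming ligand <-> leaving ligand + complex with two exchanged; complex with one exchanged -> over-reaction product; incoming ligand <-> dormant form; starting complex + incoming ligand <-> leaving ligand + complex with one exchanged; incoming ligand -> decomposed reagent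
- "hardly changes" means that all values lie within two and a half points (for a concentration: within two and a half percent of the largest)

* amount of complex with one exchanged at the end, in percent of the starting complex charged for spring, winter, autumn, midnight, in this order
* the shape of the row from first to last (rises, then falls / hardly changes / rises all the way / falls, then rises / falls all the way)

Amber does not climb straight. Its ln(1/f) gains 1.20 h⁻¹ at first but 0.182 h⁻¹ between 2.00 h and 3.00 h, a slower climb. The two exchanges take two ligands per complex at most out of amber's 10 equiv, and the reckoning here reads the slowing as free incoming ligand going some other way.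

The falling ligand curve can therefore be replaced by its mean, and one number serves: s, the exposure per equivalent, which is ln(1/f) over the equivalents charged. It is carried to 4.0 h by crediting the last hour with 0.5 of amber's gain in the hour before, a guess: s = 0.170.

The error of that replacement can be read at 3.00 h, where the amber reading gives 0.161 and the ochre reading, from a smaller charge, 0.149.

Taking the second exchange at 2 times the rate constant of the first makes m, the fraction with one exchanged, equal to f minus f·f. Amber at 0.500 h then gives 23.8% against 24% read, and ochre at 3.00 h gives 16.0% against 14% read. For a charge e: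

f = exp(−s·e), m = f − f·f

m = 13.2%, 20.5%, 25.0%, 19.1%

peak at f = 0.5: e = ln(2)/s = 4.08

The forecast, the colleague's hunch, reads 12%, 20%, 25%, 20%, rises, then falls, with 0.18 per equiv in place of s and its peak “near 4 equiv”.

The flasks gave 13.2%, 20.3%, 24.4%, 18.5%: rises, then falls, turning at 4.0 equiv, where s had put the peak at 4.08.

    complex with one exchanged + incoming ligand ⇌ leaving ligand + complex with two exchanged (K = 64.0, k = 0.0630 L mol⁻¹ min⁻¹)
    complex with one exchanged → over-reaction product (k = 2.40 × 10⁻⁴ min⁻¹)
    incoming ligand ⇌ dormant form (K = 0.340, k = 0.00200 min⁻¹)
    starting complex + incoming ligand ⇌ leaving ligand + complex with one exchanged (K = 1.90, k = 0.0370 L mol⁻¹ min⁻¹)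
    incoming ligand → decomposed reagent (k = 0.00750 min⁻¹)

Autumn at 4.00 h held 51.6% starting complex, and s gives f = 50.6% there. Put to midnight, s gives f = 25.7%, and midnight held 27.3% starting complex at 4.00 h.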